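**Plan**

1. Retrosynthetic cuts, in order: the two O–benzyl bonds and a blocking C–Br bond (hydrogenolysis); the C7–aryl bond (γ-C–H arylation of the reopened lactone with 4-iodoveratrole); the C5–O1 lactone bond (γ-C–H lactonisation of an isopropyl acid); the C3–C8 bond (enolate benzylation).
2. Enabling feature: in the lactone O1–C2(=O)–C3–C4–C5, C5 and the benzylic carbon C7 are both CH2 groups on C4 and both γ to the carboxyl carbon C2. C4 with its two arms is therefore a latent isopropyl group whose methyl groups can be functionalised one after the other from the same carboxylate.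
3. Forward order: (S)-2-hydroxy-3-methylbutanoic acid becomes its cis pivalaldehyde dioxolanone and is benzylated at C3; hydrolysis and O-silylation give the isopropyl acid. The only ring, the γ-lactone, closes in step 7; it is reopened for arylation of C7, closed again and deprotected.
4. Stereochemistry: C3 comes from the hydroxy acid by self-regeneration of stereocentres with retention. C4 is created in step 7 by selection between the two diastereotopic methyl groups under control of C3.
5. A bromine ortho to C8 on the catechol ring occupies the unhindered ortho position against carboxylate-directed aryl palladation in both C–H steps and leaves with the benzyl groups at the end. The tertiary hydroxyl travels as a TBS ether.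

Key step: step 7

Assumption: 1, 2, 4 and 16 are purchased; lactone numbering O1, C2, C3, C4, C5 is used throughout, with C7 and C8 the benzylic carbons on C4 and C3.

**Route**

Step 1
Reactants: 1 (S)-2-hydroxy-3-methylbutanoic acid; 2 pivalaldehyde
Product: 3 (2S,5S)-2-tert-butyl-5-isopropyl-1,3-dioxolan-4-one (cis)
Conditions: TsOH·H2O (cat.), H2SO4 (cat.), pentane, reflux, Dean–Stark; recrystallisation
Reagents that add atoms: none
Why: Acid-catalysed acetalisation of the α-hydroxy acid with azeotropic removal of water should give mainly the cis dioxolanone, the acetal centre C2 being set by the existing C5 centre under thermodynamic control, and recrystallisation removes the trans isomer.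

Step 2
Reactants: 4 3,4-bis(benzyloxy)benzyl alcohol
Product: 5 [4,5-bis(benzyloxy)-2-bromophenyl]methanol
Conditions: NBS (1.05 equiv), MeCN, 0 °C to rt, dark
Reagents that add atoms: N-bromosuccinimide, O=C1CCC(=O)N1Br
Why: Electrophilic aromatic bromination should occur para to one benzyloxy group and ortho to the hydroxymethyl group, the most activated unhindered position of a 3,4-dialkoxybenzyl alcohol.

Step 3
Reactants: 5 [4,5-bis(benzyloxy)-2-bromophenyl]methanol
Product: 6 1,2-bis(benzyloxy)-4-bromo-5-(bromomethyl)benzene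
Conditions: PBr3 (0.4 equiv), CH2Cl2, 0 °C
Reagents that add atoms: phosphorus tribromide, BrP(Br)Br
Why: Bromination of an electron-rich benzylic alcohol with PBr3 (substitution via the phosphite ester) is routine and leaves the aryl bromide and the benzyl ethers untouched.

Step 4
Reactants: 3 (2S,5S)-2-tert-butyl-5-isopropyl-1,3-dioxolan-4-one; 6 1,2-bis(benzyloxy)-4-bromo-5-(bromomethyl)benzene
Product: 8 (2S,5S)-5-[4,5-bis(benzyloxy)-2-bromobenzyl]-2-tert-butyl-5-isopropyl-1,3-dioxolan-4-one, via lithium enolate 7 (not isolated)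
Conditions: LDA (1.1 equiv), THF, −78 °C; then 6, THF/DMPU, −78 to −30 °C
Reagents that add atoms: none
Why: Enolate alkylation by the self-regeneration-of-stereocentres principle: the tert-butyl group at C2 shields one face of the planar enolate, so the benzylic bromide should enter trans to it, on the face that carried hydrogen, which rebuilds the quaternary centre with retention of the original configuration.

Step 5
Reactants: 8 (2S,5S)-5-[4,5-bis(benzyloxy)-2-bromobenzyl]-2-tert-butyl-5-isopropyl-1,3-dioxolan-4-one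
Product: 9 (S)-2-[4,5-bis(benzyloxy)-2-bromobenzyl]-2-hydroxy-3-methylbutanoic acid
Conditions: LiOH·H2O, THF/MeOH/H2O, 50 °C; then 1 M HCl
Reagents that add atoms: lithium hydroxide, [Li+].[OH-]
Why: Saponification of the acylal ester: hydroxide opens the dioxolanone at the carbonyl group and the hemiacetal collapses to pivalaldehyde, while the quaternary centre cannot epimerise.

Step 6
Reactants: 9 (S)-2-[4,5-bis(benzyloxy)-2-bromobenzyl]-2-hydroxy-3-methylbutanoic acid
Product: 11 (S)-2-[4,5-bis(benzyloxy)-2-bromobenzyl]-2-[(tert-butyldimethylsilyl)oxy]-3-methylbutanoic acid, via bis-TBS derivative 10 (not isolated)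
Conditions: TBSOTf (2.5 equiv), 2,6-lutidine, CH2Cl2, 0 °C to rt; then K2CO3, MeOH/THF/H2O, rt; mildly acidic work-up
Reagents that add atoms: tert-butyldimethylsilyl trifluoromethanesulfonate, CC(C)(C)[Si](C)(C)OS(=O)(=O)C(F)(F)F
Why: Silylation with the silyl triflate covers the hindered tertiary hydroxyl as well as the carboxyl group, and the labile silyl ester is then cleaved selectively by mild basic methanolysis, a standard two-stage protection of a hydroxy acid.

Step 7
Reactants: 11 (S)-2-[4,5-bis(benzyloxy)-2-bromobenzyl]-2-[(tert-butyldimethylsilyl)oxy]-3-methylbutanoic acid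
Product: 12 (3S,4S)-3-[4,5-bis(benzyloxy)-2-bromobenzyl]-3-[(tert-butyldimethylsilyl)oxy]-4-methyldihydrofuran-2(3H)-one
Conditions: Pd(CH3CN)2Cl2 (10 mol%), N-acetyl-β-alanine (20 mol%), CsHCO3 (0.5 equiv), 70% aq. TBHP (2 equiv), HFIP, 60 °C
Reagents that add atoms: none
Why: The carboxylate binds Pd(II) and, assisted by the N-acyl amino acid ligand, one γ-methyl C–H bond of the isopropyl group is cleaved by concerted metalation–deprotonation to a six-membered palladacycle; TBHP oxidises it to Pd(IV), and C5–O1 reductive elimination by the bound carboxylate releases the lactone and Pd(II). The closest known reaction type is the carboxylate-directed palladium-catalysed (and, for valine-type isopropyl acids, platinum-catalysed) C(sp3)–H lactonisation of free aliphatic acids. The five-membered ring closes in a 5-exo-tet sense, the carboxylate oxygen displacing palladium from C5. C4 becomes stereogenic through the choice between the two diastereotopic methyl groups, which C3 controls: in the chair-like palladacycle the carbon-linked bromodibenzyloxybenzyl group (larger than the oxygen-linked silyloxy group) and the spectator methyl should both sit pseudo-equatorial and hence trans, which is the (3S,4S) arrangement; a minor C4 epimer would be removed by chromatography. Site selectivity rests on three things: palladium prefers primary C–H bonds (the only β-C–H bonds are a methine and a hindered benzylic methylene, and there is no β-methyl); the ring bromine occupies the unhindered ortho position of the arene, the other ortho position being flanked by a benzyloxy group, which disfavours seven-membered aryl palladation; and the silyl ether keeps the tertiary oxygen from chelating palladium, from β-carbon elimination and from oxidative decarboxylation.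

Step 8
Reactants: 12 (3S,4S)-3-[4,5-bis(benzyloxy)-2-bromobenzyl]-3-[(tert-butyldimethylsilyl)oxy]-4-methyldihydrofuran-2(3H)-one
Product: 15 (2S,3S)-2-[4,5-bis(benzyloxy)-2-bromobenzyl]-2-[(tert-butyldimethylsilyl)oxy]-4-[(tert-butyldiphenylsilyl)oxy]-3-methylbutanoic acid, via lithium hydroxy carboxylate 13 (not isolated), via bis-TBDPS derivative 14 (not isolated)
Conditions: LiOH·H2O (1.1 equiv), THF/H2O, rt, concentrate; TBDPSCl (2.5 equiv), imidazole, DMF, rt; then K2CO3, MeOH/THF/H2O, rt; work-up at pH 4–5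
Reagents that add atoms: lithium hydroxide, [Li+].[OH-]; tert-butyl(chloro)diphenylsilane, CC(C)(C)[Si](Cl)(c1ccccc1)c1ccccc1
Why: Saponification of the lactone, O-silylation of the hydroxy carboxylate and selective cleavage of the silyl ester is the standard way to hold a γ-lactone open as a γ-silyloxy acid; no stereocentre is involved.

Step 9
Reactants: 15 (2S,3S)-2-[4,5-bis(benzyloxy)-2-bromobenzyl]-2-[(tert-butyldimethylsilyl)oxy]-4-[(tert-butyldiphenylsilyl)oxy]-3-methylbutanoic acid; 16 4-iodo-1,2-dimethoxybenzene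
Product: 17 (2S,3S)-2-[4,5-bis(benzyloxy)-2-bromobenzyl]-2-[(tert-butyldimethylsilyl)oxy]-3-{[(tert-butyldiphenylsilyl)oxy]methyl}-4-(3,4-dimethoxyphenyl)butanoic acid
Conditions: Pd(OAc)2 (10 mol%), N-acetylglycine (20 mol%), Ag2CO3 (2 equiv), 16 (2.5 equiv), HFIP, 90 °C
Reagents that add atoms: none
Why: Carboxylate-directed Pd(II)/Pd(IV) γ-C(sp3)–H arylation of a free aliphatic acid with an aryl iodide: ligand-assisted metalation of the only remaining γ-methyl group gives a six-membered palladacycle, oxidative addition of 16 and C–C reductive elimination form the C7–aryl bond and silver takes up iodide; the C4–H bond is not touched, so both stereocentres are kept, and the brominated arene offers no unhindered ortho position.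

Step 10
Reactants: 17 (2S,3S)-2-[4,5-bis(benzyloxy)-2-bromobenzyl]-2-[(tert-butyldimethylsilyl)oxy]-3-{[(tert-butyldiphenylsilyl)oxy]methyl}-4-(3,4-dimethoxyphenyl)butanoic acid
Product: 19 (3S,4S)-3-[4,5-bis(benzyloxy)-2-bromobenzyl]-4-(3,4-dimethoxybenzyl)-3-hydroxydihydrofuran-2(3H)-one, via dihydroxy acid 18 (not isolated)
Conditions: TBAF (4 equiv), THF, rt to 45 °C; then 1 M HCl, rt
Reagents that add atoms: none
Why: Fluoride cleaves both silyl ethers, and on acidification the γ-hydroxy acid closes to the five-membered lactone by intramolecular acyl substitution (5-exo-trig lactonisation), which the fully substituted C3 strongly favours.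

Step 11
Reactants: 19 (3S,4S)-3-[4,5-bis(benzyloxy)-2-bromobenzyl]-4-(3,4-dimethoxybenzyl)-3-hydroxydihydrofuran-2(3H)-one
Product: 20 (3S,4S)-3-(3,4-dihydroxybenzyl)-4-(3,4-dimethoxybenzyl)-3-hydroxydihydrofuran-2(3H)-one (CNP0142775.1)
Conditions: H2 (1 atm), 10% Pd/C, NaOAc (1.2 equiv), EtOAc/MeOH, rt
Reagents that add atoms: none
Why: Palladium-catalysed hydrogenolysis should remove both aryl benzyl ethers and the aryl bromine in one operation (O-debenzylation with hydrodehalogenation, acetate taking up HBr), while the methyl ethers, the lactone and the non-benzylic tertiary alcohol are inert.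

**Compound list**

1 | (S)-2-hydroxy-3-methylbutanoic acid | CC(C)[C@H](O)C(=O)O | starting material
2 | pivalaldehyde | CC(C)(C)C=O | starting material
3 | (2S,5S)-2-tert-butyl-5-isopropyl-1,3-dioxolan-4-one | CC(C)[C@@H]1O[C@H](C(C)(C)C)OC1=O | intermediate
4 | 3,4-bis(benzyloxy)benzyl alcohol | OCc1ccc(OCc2ccccc2)c(OCc2ccccc2)c1 | starting material
5 | [4,5-bis(benzyloxy)-2-bromophenyl]methanol | OCc1cc(OCc2ccccc2)c(OCc2ccccc2)cc1Br | intermediate
6 | 1,2-bis(benzyloxy)-4-bromo-5-(bromomethyl)benzene | BrCc1cc(OCc2ccccc2)c(OCc2ccccc2)cc1Br | intermediate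
7 | lithium enolate of 3, lithium (2S)-2-tert-butyl-5-isopropyl-1,3-dioxol-4-olate | CC(C)C1=C([O-])O[C@@H](C(C)(C)C)O1.[Li+] | intermediate
8 | (2S,5S)-5-[4,5-bis(benzyloxy)-2-bromobenzyl]-2-tert-butyl-5-isopropyl-1,3-dioxolan-4-one | CC(C)[C@]1(Cc2cc(OCc3ccccc3)c(OCc3ccccc3)cc2Br)O[C@H](C(C)(C)C)OC1=O | intermediate
9 | (S)-2-[4,5-bis(benzyloxy)-2-bromobenzyl]-2-hydroxy-3-methylbutanoic acid | CC(C)[C@@](O)(Cc1cc(OCc2ccccc2)c(OCc2ccccc2)cc1Br)C(=O)O | intermediate
10 | tert-butyldimethylsilyl (S)-2-[4,5-bis(benzyloxy)-2-bromobenzyl]-2-[(tert-butyldimethylsilyl)oxy]-3-methylbutanoate | CC(C)[C@@](O[Si](C)(C)C(C)(C)C)(Cc1cc(OCc2ccccc2)c(OCc2ccccc2)cc1Br)C(=O)O[Si](C)(C)C(C)(C)C | intermediate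
11 | (S)-2-[4,5-bis(benzyloxy)-2-bromobenzyl]-2-[(tert-butyldimethylsilyl)oxy]-3-methylbutanoic acid | CC(C)[C@@](O[Si](C)(C)C(C)(C)C)(Cc1cc(OCc2ccccc2)c(OCc2ccccc2)cc1Br)C(=O)O | intermediate
12 | (3S,4S)-3-[4,5-bis(benzyloxy)-2-bromobenzyl]-3-[(tert-butyldimethylsilyl)oxy]-4-methyldihydrofuran-2(3H)-one | C[C@H]1COC(=O)[C@]1(O[Si](C)(C)C(C)(C)C)Cc1cc(OCc2ccccc2)c(OCc2ccccc2)cc1Br | intermediate
13 | lithium (2S,3S)-2-[4,5-bis(benzyloxy)-2-bromobenzyl]-2-[(tert-butyldimethylsilyl)oxy]-4-hydroxy-3-methylbutanoate | C[C@@H](CO)[C@@](O[Si](C)(C)C(C)(C)C)(Cc1cc(OCc2ccccc2)c(OCc2ccccc2)cc1Br)C(=O)[O-].[Li+] | intermediate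
14 | tert-butyldiphenylsilyl (2S,3S)-2-[4,5-bis(benzyloxy)-2-bromobenzyl]-2-[(tert-butyldimethylsilyl)oxy]-4-[(tert-butyldiphenylsilyl)oxy]-3-methylbutanoate | C[C@@H](CO[Si](c1ccccc1)(c1ccccc1)C(C)(C)C)[C@@](O[Si](C)(C)C(C)(C)C)(Cc1cc(OCc2ccccc2)c(OCc2ccccc2)cc1Br)C(=O)O[Si](c1ccccc1)(c1ccccc1)C(C)(C)C | intermediate
15 | (2S,3S)-2-[4,5-bis(benzyloxy)-2-bromobenzyl]-2-[(tert-butyldimethylsilyl)oxy]-4-[(tert-butyldiphenylsilyl)oxy]-3-methylbutanoic acid | C[C@@H](CO[Si](c1ccccc1)(c1ccccc1)C(C)(C)C)[C@@](O[Si](C)(C)C(C)(C)C)(Cc1cc(OCc2ccccc2)c(OCc2ccccc2)cc1Br)C(=O)O | intermediate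
16 | 4-iodo-1,2-dimethoxybenzene | COc1ccc(I)cc1OC | starting material
17 | (2S,3S)-2-[4,5-bis(benzyloxy)-2-bromobenzyl]-2-[(tert-butyldimethylsilyl)oxy]-3-{[(tert-butyldiphenylsilyl)oxy]methyl}-4-(3,4-dimethoxyphenyl)butanoic acid | COc1ccc(C[C@@H](CO[Si](c2ccccc2)(c2ccccc2)C(C)(C)C)[C@@](O[Si](C)(C)C(C)(C)C)(Cc2cc(OCc3ccccc3)c(OCc3ccccc3)cc2Br)C(=O)O)cc1OC | intermediate
18 | (2S,3S)-2-[4,5-bis(benzyloxy)-2-bromobenzyl]-4-(3,4-dimethoxyphenyl)-2-hydroxy-3-(hydroxymethyl)butanoic acid | COc1ccc(C[C@@H](CO)[C@@](O)(Cc2cc(OCc3ccccc3)c(OCc3ccccc3)cc2Br)C(=O)O)cc1OC | intermediate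
19 | (3S,4S)-3-[4,5-bis(benzyloxy)-2-bromobenzyl]-4-(3,4-dimethoxybenzyl)-3-hydroxydihydrofuran-2(3H)-one | COc1ccc(C[C@H]2COC(=O)[C@]2(O)Cc2cc(OCc3ccccc3)c(OCc3ccccc3)cc2Br)cc1OC | intermediate
20 | (3S,4S)-3-(3,4-dihydroxybenzyl)-4-(3,4-dimethoxybenzyl)-3-hydroxydihydrofuran-2(3H)-one | COc1ccc(C[C@H]2COC(=O)[C@]2(O)Cc2ccc(O)c(O)c2)cc1OC | target

**Step count and risks**

Total steps: 11. Longest linear sequence: 10 steps (2, 3, 4, 5, 6, 7, 8, 9, 10, 11 from compound 4); the dioxolanone branch (step 1, from compounds 1 and 2) joins at step 4.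

Steps most likely to fail:

1. Step 7. Palladation may discriminate poorly between the two γ-methyl groups, or the alkylpalladium may lose the C4 hydrogen by β-hydride elimination before it is oxidised. The fallback sets out from bromide 6 and takes the C4 centre from a building block instead of creating it by desymmetrisation. Purchased (R)-4-methyldihydrofuran-2(3H)-one F1 would be hydroxylated through its lithium enolate (LiHMDS, then 2-(phenylsulfonyl)-3-phenyloxaziridine, THF, −78 °C), the oxidant entering trans to the methyl group, to give (3R,4S)-3-hydroxy-4-methyldihydrofuran-2(3H)-one F2. Its dianion (LDA, 2.2 equiv, THF/HMPA, −78 °C) would be alkylated with 6 on the face opposite the C4 methyl to give (3S,4S)-3-[4,5-bis(benzyloxy)-2-bromobenzyl]-3-hydroxy-4-methyldihydrofuran-2(3H)-one F3. Silylation with TBSOTf and 2,6-lutidine then returns to the route at 12.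

2. Step 9. C–H cleavage at the congested acid may be slow, and the C5 silyl ether may be lost in hot HFIP, after which relactonisation removes the directing carboxylate. The fallback sets out from 15 and uses a bidentate amide auxiliary in a non-acidic medium. The acid chloride ((COCl)2, cat. DMF) and 8-aminoquinoline would give (2S,3S)-2-[4,5-bis(benzyloxy)-2-bromobenzyl]-2-[(tert-butyldimethylsilyl)oxy]-4-[(tert-butyldiphenylsilyl)oxy]-3-methyl-N-(quinolin-8-yl)butanamide F4. Arylation with 16 (Pd(OAc)2, AgOAc, tert-amyl alcohol, 110 °C) should take place at the γ-methyl group, since the β positions are a methine and a hindered benzylic methylene, to give (2S,3S)-2-[4,5-bis(benzyloxy)-2-bromobenzyl]-2-[(tert-butyldimethylsilyl)oxy]-3-{[(tert-butyldiphenylsilyl)oxy]methyl}-4-(3,4-dimethoxyphenyl)-N-(quinolin-8-yl)butanamide F5. TBAF followed by TsOH in warm toluene frees the C5 hydroxyl, which displaces 8-aminoquinoline and closes the lactone, returning to the route at 19.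

3. Step 8. The γ-hydroxy carboxylate may re-close to the lactone before or during O-silylation, and the silyl group may move from the tertiary to the primary oxygen under base. The fallback sets out from 12 and avoids the hydroxy acid by a reduction–reoxidation detour. LiBH4 (THF, 0 °C to rt) would give (2S,3S)-2-[4,5-bis(benzyloxy)-2-bromobenzyl]-2-[(tert-butyldimethylsilyl)oxy]-3-methylbutane-1,4-diol F6. TBDPSCl and imidazole should silylate the primary hydroxyl remote from the quaternary carbon and give (2S,3S)-2-[4,5-bis(benzyloxy)-2-bromobenzyl]-2-[(tert-butyldimethylsilyl)oxy]-4-[(tert-butyldiphenylsilyl)oxy]-3-methylbutan-1-ol F7. Dess–Martin periodinane gives (2S,3S)-2-[4,5-bis(benzyloxy)-2-bromobenzyl]-2-[(tert-butyldimethylsilyl)oxy]-4-[(tert-butyldiphenylsilyl)oxy]-3-methylbutanal F8, which has no α-hydrogen. Pinnick oxidation (NaClO2, NaH2PO4, 2-methyl-2-butene) returns to the route at 15.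

**Further compounds**

F1 | step 7 | (R)-4-methyldihydrofuran-2(3H)-one | C[C@H]1COC(=O)C1
F2 | step 7 | (3R,4S)-3-hydroxy-4-methyldihydrofuran-2(3H)-one | C[C@H]1COC(=O)[C@@H]1O
F3 | step 7 | (3S,4S)-3-[4,5-bis(benzyloxy)-2-bromobenzyl]-3-hydroxy-4-methyldihydrofuran-2(3H)-one | C[C@H]1COC(=O)[C@]1(O)Cc1cc(OCc2ccccc2)c(OCc2ccccc2)cc1Br
F4 | step 9 | (2S,3S)-2-[4,5-bis(benzyloxy)-2-bromobenzyl]-2-[(tert-butyldimethylsilyl)oxy]-4-[(tert-butyldiphenylsilyl)oxy]-3-methyl-N-(quinolin-8-yl)butanamide | C[C@@H](CO[Si](c1ccccc1)(c1ccccc1)C(C)(C)C)[C@@](O[Si](C)(C)C(C)(C)C)(Cc1cc(OCc2ccccc2)c(OCc2ccccc2)cc1Br)C(=O)Nc1cccc2cccnc12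
F5 | step 9 | (2S,3S)-2-[4,5-bis(benzyloxy)-2-bromobenzyl]-2-[(tert-butyldimethylsilyl)oxy]-3-{[(tert-butyldiphenylsilyl)oxy]methyl}-4-(3,4-dimethoxyphenyl)-N-(quinolin-8-yl)butanamide | COc1ccc(C[C@@H](CO[Si](c2ccccc2)(c2ccccc2)C(C)(C)C)[C@@](O[Si](C)(C)C(C)(C)C)(Cc2cc(OCc3ccccc3)c(OCc3ccccc3)cc2Br)C(=O)Nc2cccc3cccnc23)cc1OC
F6 | step 8 | (2S,3S)-2-[4,5-bis(benzyloxy)-2-bromobenzyl]-2-[(tert-butyldimethylsilyl)oxy]-3-methylbutane-1,4-diol | C[C@@H](CO)[C@@](O[Si](C)(C)C(C)(C)C)(Cc1cc(OCc2ccccc2)c(OCc2ccccc2)cc1Br)CO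
F7 | step 8 | (2S,3S)-2-[4,5-bis(benzyloxy)-2-bromobenzyl]-2-[(tert-butyldimethylsilyl)oxy]-4-[(tert-butyldiphenylsilyl)oxy]-3-methylbutan-1-ol | C[C@@H](CO[Si](c1ccccc1)(c1ccccc1)C(C)(C)C)[C@@](O[Si](C)(C)C(C)(C)C)(Cc1cc(OCc2ccccc2)c(OCc2ccccc2)cc1Br)CO
F8 | step 8 | (2S,3S)-2-[4,5-bis(benzyloxy)-2-bromobenzyl]-2-[(tert-butyldimethylsilyl)oxy]-4-[(tert-butyldiphenylsilyl)oxy]-3-methylbutanal | C[C@@H](CO[Si](c1ccccc1)(c1ccccc1)C(C)(C)C)[C@@](O[Si](C)(C)C(C)(C)C)(Cc1cc(OCc2ccccc2)c(OCc2ccccc2)cc1Br)C=O
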